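The central ring is cut at C3–C4 and read as a rearranged 2-pyrone. Ring atoms C4, C5, C6, C1 and C2 are C2–C6 of triacetic acid lactone and C3 is its 6-methyl carbon, so the alternating oxygens on C2, C4 and C6 and the two different arms on C3 and C5 are in place before the arene exists. In one operation methoxide opens the lactone and the terminal ketone enolate closes onto the ester, forming the carbocycle and the C3–C4 bond. The precursor is a 4-methoxy-2-pyrone with the isopropyl arm on pyrone C3 and the isobutyl arm on the 6-methylene, both trione enols masked as methyl ethers.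

Key step: step 7

Assumption: the sense of induction of the quinine-derived squaramide (step 5) is taken as drawn; if it proves opposite, the quinidine-derived pseudo-enantiomer is used with no other change. The enantiomer of the diether (step 6) is chosen to deliver 15 as drawn.

Step 1
Reactants: 1 1-(2,4,6-trihydroxyphenyl)ethan-1-one (2,4,6-trihydroxyacetophenone)
Product: 2 2-acetyl-3-hydroxy-4,4,6,6-tetramethylcyclohex-2-ene-1,5-dione (acetylsyncarpic acid)
Conditions: NaOMe, MeI, MeOH, reflux
Reagents that add atoms: iodomethane, CI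
Why: Base-mediated exhaustive C-methylation of the phloroglucinol enolates (dearomatising alkylation) should stop at the tetramethyl stage because the acetyl-bearing carbon stays enolised as a β-triketone anion.

Step 2
Reactants: 2 acetylsyncarpic acid
Product: 3 5-hydroxy-2,2,6,6-tetramethylcyclohex-4-ene-1,3-dione (syncarpic acid)
Conditions: 6 M HCl (aq), reflux
Reagents that add atoms: none
Why: Acid-promoted retro-Claisen deacetylation of the 2-acyl trione should give the parent enolised trione, the quaternary carbons being inert.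

Step 3
Reactants: 3 syncarpic acid; 4 2-methylpropanal (isobutyraldehyde)
Product: 6 2,2,4,4-tetramethyl-6-(2-methylpropylidene)cyclohexane-1,3,5-trione, via piperidine Mannich base 5 (not isolated)
Conditions: piperidine (1 equiv), CH2Cl2, rt; then 1 M HCl (aq)
Reagents that add atoms: none
Why: A Knoevenagel condensation run through the Mannich base should store the electrophilic alkylidene trione until acid eliminates piperidine, which prevents addition of a second trione, and no stereocentre remains.

Step 4
Reactants: 3 syncarpic acid; 7 3-methylbutanal (isovaleraldehyde)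
Product: 9 2,2,4,4-tetramethyl-6-(3-methylbutylidene)cyclohexane-1,3,5-trione, via piperidine Mannich base 8 (not isolated)
Conditions: piperidine (1 equiv), CH2Cl2, rt; then 1 M HCl (aq)
Reagents that add atoms: none
Why: The same Mannich-mediated Knoevenagel condensation should deliver the second alkylidene trione, which is used freshly because its γ-hydrogens make it prone to deconjugation.

Step 5
Reactants: 10 4-hydroxy-6-methyl-2H-pyran-2-one (triacetic acid lactone); 6 2,2,4,4-tetramethyl-6-(2-methylpropylidene)cyclohexane-1,3,5-trione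
Product: 12 4-methoxy-3-[(1S)-1-(2-methoxy-3,3,5,5-tetramethyl-4,6-dioxocyclohex-1-en-1-yl)-2-methylpropyl]-6-methyl-2H-pyran-2-one, via bis-enol Michael adduct 11 (not isolated)
Conditions: quinine-derived squaramide catalyst (3-[3,5-bis(trifluoromethyl)anilino]-4-[(9-deoxy-epi-quinin-9-yl)amino]cyclobut-3-ene-1,2-dione, 5 mol %), THF/CH2Cl2, −20 °C; then TMSCHN2, MeOH, 0 °C
Reagents that add atoms: (trimethylsilyl)diazomethane, C[Si](C)(C)C=[N+]=[N-]
Why: In this bifunctional squaramide-catalysed Michael addition the quinuclidine deprotonates the 4-hydroxypyrone and the squaramide binds a trione carbonyl, so that pyrone C3 attacks one face of the alkylidene carbon (catalyst control sets the arm stereocentre), and neutral O-methylation of both vinylogous acids by the diazoalkane then locks the adduct against retro-Michael racemisation (any 2-methoxy-4-pyranone isomer is removed by chromatography).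

Step 6
Reactants: 12 the 4-methoxy-6-methylpyrone carrying the isopropyl arm; 9 2,2,4,4-tetramethyl-6-(3-methylbutylidene)cyclohexane-1,3,5-trione
Product: 15 4-methoxy-6-[(2R)-2-(2-methoxy-3,3,5,5-tetramethyl-4,6-dioxocyclohex-1-en-1-yl)-4-methylpentyl]-3-[(1S)-1-(2-methoxy-3,3,5,5-tetramethyl-4,6-dioxocyclohex-1-en-1-yl)-2-methylpropyl]-2H-pyran-2-one, via lithium dienolate 13 (not isolated), via lithium trione enolate 14 (not isolated)
Conditions: LiN(SiMe3)2, chiral 1,2-dimethoxy-1,2-diphenylethane (the enantiomer that gives the (2R) methine of 15), toluene, −78 °C; then 9, −78 °C; then MeOTf, −78 → −20 °C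
Reagents that add atoms: methyl trifluoromethanesulfonate, COS(=O)(=O)C(F)(F)F
Why: Proposed new method: the 6-methyl group of 12 is the doubly vinylogous α-position of the lactone and is deprotonated to dienolate 13, whose exocyclic carbon adds 1,4 to the alkylidene carbon of 9 (the carbonyls are shielded by the flanking gem-dimethyl groups) within a lithium aggregate carrying the C2-symmetric diether, so that one face of the planar acceptor is favoured and the new methine is set under ligand control (the minor epimer is a diastereomer and is removed by chromatography), after which the hard methylating agent O-alkylates trione enolate 14; the closest known reaction type is the chiral-diether-mediated enantioselective Michael addition of lithium ester enolates to unsaturated esters, combined with the established alkylation and aldol chemistry of lithiated 4-methoxy-6-methyl-2-pyrone.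

Step 7
Reactants: 15 the 4-methoxy-2-pyrone carrying both arms
Product: 17 5-methoxy-2-[(1R)-1-(2-methoxy-3,3,5,5-tetramethyl-4,6-dioxocyclohex-1-en-1-yl)-3-methylbutyl]-4-[(1R)-1-(2-methoxy-3,3,5,5-tetramethyl-4,6-dioxocyclohex-1-en-1-yl)-2-methylpropyl]benzene-1,3-diol, via ring-opened keto ester 16 (not isolated)
Conditions: NaOMe, MeOH, 65 °C; then AcOH, 0 °C
Reagents that add atoms: none
Why: Methoxide adds to the lactone carbonyl of 15 and opens the ring to keto ester 16, the ketone enolates equilibrate, and the enolate on the methylene next to the isobutyl-arm methine (the former 6-CH2 carbon) attacks the ester, expels methoxide and the resulting cyclohexenedione tautomerises to the resorcinol, an irreversible aromatisation that drains the equilibrium. The closest known reaction type is the alkoxide-induced conversion of 4-methoxy-6-methyl-2-pyrone into 5-methoxyresorcinol and the Claisen cyclisation of 3,5-dioxo esters. The carbocycle closes by a 6-(enolendo)-exo-trig Claisen (Dieckmann-type) attack. No stereocentre is created, and the two existing methines should survive because their C–H bonds are only cross-conjugated and the enol ethers cannot leave as carbanions, which excludes epimerisation and β-elimination. The step needs C-acylation through the less acidic terminal enolate in preference to O-acylation back to the pyrone, and it needs the vinylogous esters to stay intact; the first is secured because re-lactonisation merely regenerates 15 while aromatisation is irreversible, the second because every exchangeable alkoxy group is methoxy, so exchange with methoxide is degenerate.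

Step 8
Reactants: 17 the 2,4-disubstituted 5-methoxyresorcinol; 18 hexanoyl chloride
Product: 19 1-{2,4-dihydroxy-6-methoxy-3-[(1R)-1-(2-methoxy-3,3,5,5-tetramethyl-4,6-dioxocyclohex-1-en-1-yl)-3-methylbutyl]-5-[(1R)-1-(2-methoxy-3,3,5,5-tetramethyl-4,6-dioxocyclohex-1-en-1-yl)-2-methylpropyl]phenyl}hexan-1-one
Conditions: TiCl4, CH2Cl2, −20 → 0 °C
Reagents that add atoms: none
Why: Friedel–Crafts acylation of the titanium phenoxide should occur at the only unsubstituted ring carbon, which is activated by three oxygens, and the low temperature should spare the benzylic methines.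

Step 9
Reactants: 19 the hexanoyl tri-O-methyl compound
Product: 20 1-{2,4,6-trihydroxy-3-[(1R)-1-(2-hydroxy-3,3,5,5-tetramethyl-4,6-dioxocyclohex-1-en-1-yl)-3-methylbutyl]-5-[(1R)-1-(2-hydroxy-3,3,5,5-tetramethyl-4,6-dioxocyclohex-1-en-1-yl)-2-methylpropyl]phenyl}hexan-1-one
Conditions: BCl3, CH2Cl2, −78 → 0 °C; then H2O
Reagents that add atoms: none
Why: In this Lewis acid demethylation BCl3 chelated between the aryl ketone and the ortho methoxy group cleaves that ether, chloride likewise dealkylates the two boron-bound vinylogous esters, and no bond at either stereocentre is involved.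

Compound list
1 | 1-(2,4,6-trihydroxyphenyl)ethan-1-one | CC(=O)c1c(O)cc(O)cc1O | starting material
2 | 2-acetyl-3-hydroxy-4,4,6,6-tetramethylcyclohex-2-ene-1,5-dione | CC(=O)C1=C(O)C(C)(C)C(=O)C(C)(C)C1=O | intermediate
3 | 5-hydroxy-2,2,6,6-tetramethylcyclohex-4-ene-1,3-dione (syncarpic acid) | OC1=CC(=O)C(C)(C)C(=O)C1(C)C | intermediate
4 | 2-methylpropanal | CC(C)C=O | starting material
5 | 3-hydroxy-4,4,6,6-tetramethyl-2-[2-methyl-1-(piperidin-1-yl)propyl]cyclohex-2-ene-1,5-dione (racemic Mannich base) | CC(C)C(N1CCCCC1)C1=C(O)C(C)(C)C(=O)C(C)(C)C1=O | intermediate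
6 | 2,2,4,4-tetramethyl-6-(2-methylpropylidene)cyclohexane-1,3,5-trione | CC(C)C=C1C(=O)C(C)(C)C(=O)C(C)(C)C1=O | intermediate
7 | 3-methylbutanal | CC(C)CC=O | starting material
8 | 3-hydroxy-4,4,6,6-tetramethyl-2-[3-methyl-1-(piperidin-1-yl)butyl]cyclohex-2-ene-1,5-dione (racemic Mannich base) | CC(C)CC(N1CCCCC1)C1=C(O)C(C)(C)C(=O)C(C)(C)C1=O | intermediate
9 | 2,2,4,4-tetramethyl-6-(3-methylbutylidene)cyclohexane-1,3,5-trione | CC(C)CC=C1C(=O)C(C)(C)C(=O)C(C)(C)C1=O | intermediate
10 | 4-hydroxy-6-methyl-2H-pyran-2-one (triacetic acid lactone) | CC1=CC(O)=CC(=O)O1 | starting material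
11 | 4-hydroxy-3-[(1S)-1-(2-hydroxy-3,3,5,5-tetramethyl-4,6-dioxocyclohex-1-en-1-yl)-2-methylpropyl]-6-methyl-2H-pyran-2-one | CC1=CC(O)=C([C@H](C2=C(O)C(C)(C)C(=O)C(C)(C)C2=O)C(C)C)C(=O)O1 | intermediate
12 | 4-methoxy-3-[(1S)-1-(2-methoxy-3,3,5,5-tetramethyl-4,6-dioxocyclohex-1-en-1-yl)-2-methylpropyl]-6-methyl-2H-pyran-2-one | CC1=CC(OC)=C([C@H](C2=C(OC)C(C)(C)C(=O)C(C)(C)C2=O)C(C)C)C(=O)O1 | intermediate
13 | lithium dienolate of 12 (6-methyl deprotonated, 6-methylene-6H-pyran-2-olate form; arm stereocentre as in 12) | [Li+].[O-]C1=C([C@H](C2=C(OC)C(C)(C)C(=O)C(C)(C)C2=O)C(C)C)C(OC)=CC(=C)O1 | intermediate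
14 | lithium trione enolate of the Michael adduct (15 with the methoxy group of the (2R)-isobutyl arm replaced by OLi) | O=C1OC(C[C@@H](CC(C)C)C2=C([O-])C(C)(C)C(=O)C(C)(C)C2=O)=CC(OC)=C1[C@H](C1=C(OC)C(C)(C)C(=O)C(C)(C)C1=O)C(C)C.[Li+] | intermediate
15 | 4-methoxy-6-[(2R)-2-(2-methoxy-3,3,5,5-tetramethyl-4,6-dioxocyclohex-1-en-1-yl)-4-methylpentyl]-3-[(1S)-1-(2-methoxy-3,3,5,5-tetramethyl-4,6-dioxocyclohex-1-en-1-yl)-2-methylpropyl]-2H-pyran-2-one | O=C1OC(C[C@@H](CC(C)C)C2=C(OC)C(C)(C)C(=O)C(C)(C)C2=O)=CC(OC)=C1[C@H](C1=C(OC)C(C)(C)C(=O)C(C)(C)C1=O)C(C)C | intermediate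
16 | methyl (2E,7R)-3-methoxy-7-(2-methoxy-3,3,5,5-tetramethyl-4,6-dioxocyclohex-1-en-1-yl)-2-[(1S)-1-(2-methoxy-3,3,5,5-tetramethyl-4,6-dioxocyclohex-1-en-1-yl)-2-methylpropyl]-9-methyl-5-oxodec-2-enoate | COC(=O)/C([C@H](C1=C(OC)C(C)(C)C(=O)C(C)(C)C1=O)C(C)C)=C(/OC)CC(=O)C[C@@H](CC(C)C)C1=C(OC)C(C)(C)C(=O)C(C)(C)C1=O | intermediate
17 | 5-methoxy-2-[(1R)-1-(2-methoxy-3,3,5,5-tetramethyl-4,6-dioxocyclohex-1-en-1-yl)-3-methylbutyl]-4-[(1R)-1-(2-methoxy-3,3,5,5-tetramethyl-4,6-dioxocyclohex-1-en-1-yl)-2-methylpropyl]benzene-1,3-diol | c1c(O)c([C@@H](CC(C)C)C2=C(OC)C(C)(C)C(=O)C(C)(C)C2=O)c(O)c([C@H](C2=C(OC)C(C)(C)C(=O)C(C)(C)C2=O)C(C)C)c1OC | intermediate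
18 | hexanoyl chloride | CCCCCC(Cl)=O | starting material
19 | 1-{2,4-dihydroxy-6-methoxy-3-[(1R)-1-(2-methoxy-3,3,5,5-tetramethyl-4,6-dioxocyclohex-1-en-1-yl)-3-methylbutyl]-5-[(1R)-1-(2-methoxy-3,3,5,5-tetramethyl-4,6-dioxocyclohex-1-en-1-yl)-2-methylpropyl]phenyl}hexan-1-one | CCCCCC(=O)c1c(O)c([C@@H](CC(C)C)C2=C(OC)C(C)(C)C(=O)C(C)(C)C2=O)c(O)c([C@H](C2=C(OC)C(C)(C)C(=O)C(C)(C)C2=O)C(C)C)c1OC | intermediate
20 | 1-{2,4,6-trihydroxy-3-[(1R)-1-(2-hydroxy-3,3,5,5-tetramethyl-4,6-dioxocyclohex-1-en-1-yl)-3-methylbutyl]-5-[(1R)-1-(2-hydroxy-3,3,5,5-tetramethyl-4,6-dioxocyclohex-1-en-1-yl)-2-methylpropyl]phenyl}hexan-1-one | CCCCCC(=O)c1c(O)c([C@@H](CC(C)C)C2=C(O)C(C)(C)C(=O)C(C)(C)C2=O)c(O)c([C@H](C2=C(O)C(C)(C)C(=O)C(C)(C)C2=O)C(C)C)c1O | target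

Total step count: 9. Longest linear sequence: 8 steps (1, 2, 3, 5, 6, 7, 8, 9, from compound 1); step 4 is a one-step branch from 3.

Steps most likely to fail

Step 6 (labelled step). The ligand-bound dienolate may show poor facial selectivity toward the unchelated, very reactive acceptor, and proton transfer from the acidic γ-methylene of 9 may quench part of the nucleophile. The fallback uses known chemistry and sets out from 12 and 9. The dienolate is generated with LiN(SiMe3)2 in THF at −78 °C without chiral ligand, added to 9 and trapped with MeOTf, as in the established reactions of lithiated 4-methoxy-6-methyl-2-pyrone with electrophiles. This should give 15 together with its epimer at the new methine, 4-methoxy-6-[(2S)-2-(2-methoxy-3,3,5,5-tetramethyl-4,6-dioxocyclohex-1-en-1-yl)-4-methylpentyl]-3-[(1S)-1-(2-methoxy-3,3,5,5-tetramethyl-4,6-dioxocyclohex-1-en-1-yl)-2-methylpropyl]-2H-pyran-2-one F1. Because the isopropyl arm is already enantioenriched, the two are diastereomers and are separated by preparative HPLC. The route is rejoined at 15.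

Step 7 (key step). Claisen closure through the terminal enolate may be too slow at the hindered, push-pull-deactivated ester, so that the open form simply returns to the pyrone. Prolonged heating with methoxide may then cause retro-Claisen opening of the masked trione rings or attack of the product phenoxide on a neighbouring vinylogous ester. The fallback separates opening from closure and sets out from 15. Mg(OMe)2 in MeOH at room temperature opens the lactone, and the magnesium chelate allows keto ester 16 to be isolated. Excess LiN(i-Pr)2 in THF, −78 → 0 °C, then forms the dianion, whose terminal carbanion should close onto the ester under kinetic, alkoxide-free conditions (polyanion Claisen cyclisation). The route is rejoined at 17, and no new compound is made.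

Step 8. The free phenols may undergo O-acylation, may attack the Lewis-acid-activated vinylogous esters with loss of methanol to give chromenes, or an arm may be lost by retro-Friedel–Crafts cleavage under TiCl4/HCl. The fallback caps the phenols first and sets out from 17. Me2SO4 and K2CO3 in acetone should give 1,3,5-trimethoxy-2-[(1R)-1-(2-methoxy-3,3,5,5-tetramethyl-4,6-dioxocyclohex-1-en-1-yl)-3-methylbutyl]-4-[(1R)-1-(2-methoxy-3,3,5,5-tetramethyl-4,6-dioxocyclohex-1-en-1-yl)-2-methylpropyl]benzene F2. Acylation of this phenol-free arene with 18 and TiCl4 in CH2Cl2 should give 1-{2,4,6-trimethoxy-3-[(1R)-1-(2-methoxy-3,3,5,5-tetramethyl-4,6-dioxocyclohex-1-en-1-yl)-3-methylbutyl]-5-[(1R)-1-(2-methoxy-3,3,5,5-tetramethyl-4,6-dioxocyclohex-1-en-1-yl)-2-methylpropyl]phenyl}hexan-1-one F3. BBr3 in CH2Cl2, −78 °C → rt, then removes all five methyl groups. This bypasses 19 and rejoins the route at 20.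

Further compounds
F1 | step 6 | 4-methoxy-6-[(2S)-2-(2-methoxy-3,3,5,5-tetramethyl-4,6-dioxocyclohex-1-en-1-yl)-4-methylpentyl]-3-[(1S)-1-(2-methoxy-3,3,5,5-tetramethyl-4,6-dioxocyclohex-1-en-1-yl)-2-methylpropyl]-2H-pyran-2-one | O=C1OC(C[C@H](CC(C)C)C2=C(OC)C(C)(C)C(=O)C(C)(C)C2=O)=CC(OC)=C1[C@H](C1=C(OC)C(C)(C)C(=O)C(C)(C)C1=O)C(C)C
F0 | step 7 | none | none
F2 | step 8 | 1,3,5-trimethoxy-2-[(1R)-1-(2-methoxy-3,3,5,5-tetramethyl-4,6-dioxocyclohex-1-en-1-yl)-3-methylbutyl]-4-[(1R)-1-(2-methoxy-3,3,5,5-tetramethyl-4,6-dioxocyclohex-1-en-1-yl)-2-methylpropyl]benzene | c1c(OC)c([C@@H](CC(C)C)C2=C(OC)C(C)(C)C(=O)C(C)(C)C2=O)c(OC)c([C@H](C2=C(OC)C(C)(C)C(=O)C(C)(C)C2=O)C(C)C)c1OC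
F3 | step 8 | 1-{2,4,6-trimethoxy-3-[(1R)-1-(2-methoxy-3,3,5,5-tetramethyl-4,6-dioxocyclohex-1-en-1-yl)-3-methylbutyl]-5-[(1R)-1-(2-methoxy-3,3,5,5-tetramethyl-4,6-dioxocyclohex-1-en-1-yl)-2-methylpropyl]phenyl}hexan-1-one | CCCCCC(=O)c1c(OC)c([C@@H](CC(C)C)C2=C(OC)C(C)(C)C(=O)C(C)(C)C2=O)c(OC)c([C@H](C2=C(OC)C(C)(C)C(=O)C(C)(C)C2=O)C(C)C)c1OC
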